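## Structural features

The target is a tridepside: three benzene rings joined in a line by two aryl ester links. The carboxyl of ring A esterifies the C4 oxygen of ring B, the carboxyl of ring B esterifies the C4 oxygen of ring C, and the carboxyl of ring C is free. Ring A is a 4-hydroxy-2,3-dimethoxy-6-methylbenzoyl unit; rings B and C are orsellinic acid units (2-hydroxyl, 6-methyl, oxygen at C4). There is no stereocentre. Every carbonyl group is flanked by two ortho substituents, so each ester formation is hindered and each acid is electron-rich. The fragile groups are the two aryl esters (cleaved or transferred by bases and nucleophiles), the salicylic acid terminus of ring C (prone to decarboxylation under acid or heat) and the free phenols. The real difficulty is the differentiation of oxygens: on ring A, O4 is free while O2 and O3 are methylated; on rings B and C, O4 is acylated while O2 stays free. The key step exploits ring C, where C1 bears the carboxyl, C2 and C4 oxygen, C3 and C5 hydrogen and C6 the methyl group. This pattern maps onto a ketene carbon (C4), an ynol ether (C3, C2) and an isopropenyl-substituted carbene carbon (C5, C6, C1), so the ring forms with O4 free and O2 silylated.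

## Logic of the disconnections

28 is traced to 27 by cutting the two O–benzyl bonds (ether on ring B, ester on ring C), and 27 to 26 by cutting the two O–Si bonds (O4 of ring A, O2 of ring C). The acid and the phenols are thus revealed last, by neutral hydrogenolysis after a buffered fluoride step, so the decarboxylation-prone terminus never meets acid, base or heat. The gain is that all earlier intermediates are neutral esters and ethers. The demand is that fluoride spares two aryl esters and that hydrogenolysis stops at the benzylic C–O bonds.

26 is cut at the ester C(=O)–O bond between the ring B carbonyl and O4 of ring C, giving 24 and 14. The cut is convergent and divides the molecule into pieces of similar size. The forward step needs a phenol whose only free hydroxyl is O4 (this is what the key step delivers in 14) and a strong activation of the hindered acid (mixed anhydride 25).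

14 is cut at C1–C2, C3–C4 and C4–C5 and, through a retro-Wolff shift, at C1–C6, leading to 4 and 9. The reason is that the ring then arises with its two oxygens already different, one as a free hydroxyl and one as a silyl ether. The gain is an acyclic diazo keto ester and a two-carbon alkyne. The forward step must favour (2+2) addition of the ketene over other modes and passes through 10, 11, 12 and 13. The structures of 4, 9 and 14 need no correction, since the atom mapping is self-consistent.

4 is traced to 3 by a change of oxidation level at C3, and 3 is cut at C2–C3 into 1 and 2. The diazo carbon thus arrives in place and the enone is unveiled only in the last operation. A route through a free γ,δ-unsaturated β-keto ester with late diazo transfer was set aside, because such keto esters oligomerise by Michael addition under base. The gain is two purchasable compounds and two steps. The demand is 1,2-addition to 2 and an oxidant that leaves the diazo group alone.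

9 is cut at O–Si and at C–O, back through 8 and 7 to 5 and 6. The two carbons come from the simplest alkyne and the oxygen from a peroxide donor. The demand is mono-metalation of 5 and silylation of 8 at oxygen, which the bulk of 6 favours.

24 is traced to 23 by lowering the carboxyl to a formyl group, 23 to 22 by cutting the O–benzyl bond, and 22 is cut at the ester C(=O)–O bond between the ring A carbonyl and O4 of ring B into 19 and 20. The formyl group serves as a masked carboxyl that cannot be acylated and that ties O2–H of 20 into a hydrogen bond, so ring B needs no protection before the coupling. The demand is site selectivity for O4 over O2 and a mild oxidation afterwards.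

19 is cut at the C1–carboxyl bond to give 17 (through 18), 17 at O–Si to give 16, and 16 is traced to 15 by changing methyl back to formyl. The full oxygen pattern of ring A is bought with 15, so only one carbon has to be added. The demand is that lithiation occur between the outer methoxy group and the methyl group and not beside the silyl ether. The bulky, non-coordinating silyl group secures this and later leaves together with the silyl group of ring C.

## Other disconnections considered

Alternative 1: The cut removes both adjacent carbon substituents of ring A, the C6–methyl and the C1–carboxyl bonds. It leads to the aryne 1,2-didehydro-3,4-dimethoxy-5-(triisopropylsilyloxy)benzene A3 and, behind it, to 2-iodo-3,4-dimethoxy-5-(triisopropylsilyloxy)phenyl 4-chlorobenzenesulfonate A2.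
- Forward step: i-PrMgCl would exchange the iodine of A2 and the arylmagnesium would expel the neighbouring sulfonate to give A3. MeMgCl under CuI catalysis would deliver methyl to C6, and the carbon–magnesium bond left at C1 would be carboxylated with CO2 to 2,3-dimethoxy-6-methyl-4-(triisopropylsilyloxy)benzoic acid A1. No ring is closed.
- In favour: two carbon–carbon bonds of the most crowded ring would form in one flask. The reacting positions are coded by iodine and sulfonate, so no choice between two ring C–H bonds arises. The C2 methoxy group should steer methyl to the distal carbon, because the charge then develops at C1 beside the withdrawing oxygen.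
- Against: A2 has a single ring hydrogen and needs its own regioselective iodination and several preparatory steps. The orientation of the addition rests on one inductive effect. The step serves ring A only.
- Comparison: A1 is identical with 19, which the chosen plan reaches from 17 in one lithiation–carboxylation, so the chosen route is shorter for ring A. On positional certainty the alternative is the better, because the lithiation of 17 must discriminate between two flanked C–H bonds. Both are polar organometallic steps with close analogy and both are better founded than step 4. The alternative spends its strategic step on the ring that is hardest to buy, whereas the chosen key step builds ring C, the easiest of the three to obtain. On that point the alternative is better placed, but it does nothing to tell O2 and O4 of ring C apart.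

Alternative 2: Ring A is cut at C1–C6 and C3–C4 at the cyclohexanedione oxidation level, leading to methyl 4-methoxy-3-oxobutanoate A5 and methyl (E)-but-2-enoate A6.
- Forward step: NaOMe would effect Michael addition of the A5 enolate to A6 and Dieckmann closure of the methoxy-bearing carbon onto the distal ester, giving methyl 3-methoxy-6-methyl-2,4-dioxocyclohexane-1-carboxylate A4. Dehydrogenation would give methyl 2,4-dihydroxy-3-methoxy-6-methylbenzoate A7.
- In favour: the inputs are cheap and acyclic. Every substituent is placed by connectivity, so no aromatic regioselectivity is needed. The O3 methoxy group is present from the start. The stereocentres of A4 are irrelevant because they vanish on aromatisation.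
- Against: aromatisation of an alkoxy-substituted dihydroresorcinol calls for an oxidant that does not halogenate or over-oxidise the electron-rich product. The Dieckmann step must engage the more hindered, oxygen-substituted carbon. A7 still needs protection of O4, methylation of the chelated O2 and saponification of a doubly ortho-substituted methyl ester, which is slow.
- Comparison: about five operations would lead to a protected ring A acid, against three (steps 5 to 7), so the chosen route is shorter for this ring. In regiochemical certainty and in reliance on classical enolate chemistry the alternative is the better. Neither plan has a stereochemical problem. Like alternative 1 it leaves ring C and its oxygen differentiation untouched, so it complements the benzannulation and does not replace it.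

Alternative 3: Ring B is cut at C1–C6 together with the ester bond from its carbonyl to O4 of ring C, leading to 6-(2,4-dioxopentyl)-2,2-dimethyl-4H-1,3-dioxin-4-one A9 and benzyl 2,4-dihydroxy-6-methylbenzoate A10.
- Forward step: heating A9 would induce retro-(4+2) fragmentation to the acylketene oct-1-ene-1,3,5,7-tetraone A12. The unchelated O4–H of A10 would capture it to give benzyl 2-hydroxy-6-methyl-4-[(3,5,7-trioxooctanoyl)oxy]benzoate A11. Et3N would then drive aldol condensation of C2 onto C7 with dehydration and enolisation, closing ring B in benzyl 4-(2,4-dihydroxy-6-methylbenzoyl)oxy-2-hydroxy-6-methylbenzoate A8.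
- In favour: the inter-ring ester and ring B would form in one operation without protecting groups on ring B. Ring C is bought. In A8 the only unchelated phenol is O4–H of ring B, ready for acylation with 19.
- Against: A11 is an aryl ester of a polyketo acid, and its aryloxide is a good leaving group. Lactonisation to a hydroxypyranone with loss of A10, or ester exchange, may therefore compete with the aldol closure under amine base. Ketene capture must also distinguish the two phenols of A10, and A9 has to be prepared.
- Comparison: this plan uses the innate difference between chelated and free phenols where the chosen plan builds the difference into ring C. In step economy and protecting-group economy it is the better (roughly nine to ten steps overall against thirteen). Its aromatisation also has closer analogy than step 4. The chosen plan is the equal or the better only in that no base-sensitive polyketo aryl ester is handled and that O2 of ring C is positively masked during the coupling.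

Key step: step 4

Assumption: 1, 2, 5, 6, 15 and 20 are taken as purchasable; ring positions are numbered within each benzoyl unit, with C1 bearing the carbonyl carbon and C6 the methyl group.

## Route

Step 1
Reactants: 1 benzyl diazoacetate; 2 methacrolein (2-methylprop-2-enal)
Product: 3 benzyl 2-diazo-3-hydroxy-4-methylpent-4-enoate (racemic)
Conditions: DBU (10 mol %), MeCN, rt
Reagents that add atoms: none
Why: DBU-catalysed aldol-type addition of the diazoacetate carbon to the aldehyde; the stabilised diazo anion should add 1,2 to the α-branched enal. The new carbinol centre forms as a racemate, which is immaterial because step 2 removes it.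

Step 2
Reactants: 3 benzyl 2-diazo-3-hydroxy-4-methylpent-4-enoate
Product: 4 benzyl 2-diazo-4-methyl-3-oxopent-4-enoate
Conditions: IBX, DMSO, rt
Reagents that add atoms: none
Why: IBX oxidation of a secondary allylic alcohol; α-diazo-β-hydroxy esters are known to give α-diazo-β-keto esters under such neutral conditions without loss of N2. The enone appears only here, so no base meets the Michael acceptor.

Step 3
Reactants: 5 acetylene; 6 chlorotriisopropylsilane
Product: 9 (triisopropylsilyloxy)acetylene, via lithium acetylide 7 (not isolated), via lithium ethynolate 8 (not isolated)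
Conditions: 5 (excess), n-BuLi, THF, −78 °C; t-BuOOLi [t-BuOOH, LiN(SiMe3)2], −78 → −10 °C; 6, −78 → 0 °C
Reagents that add atoms: tert-butyl hydroperoxide, CC(C)(C)OO
Why: Electrophilic oxygenation of a lithium acetylide by lithium tert-butyl peroxide (attack of the acetylide carbon on the peroxide oxygen, loss of t-BuOLi) should give the ynolate, which bulky silyl chlorides are known to trap at oxygen. Excess 5 keeps the acetylide monolithiated.

Step 4
Reactants: 4 benzyl 2-diazo-4-methyl-3-oxopent-4-enoate; 9 (triisopropylsilyloxy)acetylene
Product: 14 benzyl 4-hydroxy-6-methyl-2-(triisopropylsilyloxy)benzoate, via vinylketene 10 (not isolated), via vinylcyclobutenone 11 (not isolated), via dienylketene 12 (not isolated), via cyclohexadienone 13 (not isolated)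
Conditions: 9 (2.5 equiv), hν (254 nm), ClCH2CH2Cl, rt; then 80 °C in the dark
Reagents that add atoms: none
Why: Proposed new method: a photochemical Wolff rearrangement–benzannulation in which the vinylketene carries an ester group, the closest known reaction type being the Danheiser benzannulation of vinylketenes, made by photochemical Wolff rearrangement of unsaturated α-diazo ketones, with siloxyalkynes; the reasoning is as follows. Light should expel N2 from 4, and the isopropenyl group, the only carbon substituent on the ketone side and a far better migrating group than benzyloxy, should shift to the carbene carbon (C1–C6) to give ketene 10. The CH carbon of 9, the nucleophilic terminus of the ynol ether, should attack the ketene carbon (C3–C4), and the malonate-type enolate so formed should close at carbon onto the silyloxy-stabilised cation (C1–C2) to give cyclobutenone 11, with a regiochemistry fixed by the polarity of both partners. On heating, 11 should open by reversible 4π electrocyclic cleavage to dienylketene 12, and the isomer with the isopropenyl group cis to the ketene should be drained by 6π electrocyclisation (C4–C5), the mode by which ring C closes, to dienone 13, which enolises to phenol 14. No stereocentre is present in 14; the quaternary carbon of 11 is racemic and is lost on ring opening. The step needs selectivity for (2+2) addition over hetero-(4+2) addition through the ester carbonyl and over direct (4+2) addition across the vinylketene, which would put the silyl group on O4; the weak donor ability of an alkoxycarbonyl oxygen, the bulk of the triisopropylsilyl group and the two-stage protocol (light at room temperature, then heat without ketene present) are meant to secure it, but the substrate does not enforce it. Because the ketene oxygen ends as the free O4–H and the alkyne oxygen as the O2 silyl ether, the two oxygens of ring C are told apart by the construction.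

Step 5
Reactants: 15 3-hydroxy-4,5-dimethoxybenzaldehyde
Product: 16 2,3-dimethoxy-5-methylphenol
Conditions: H2 (4 atm), Pd/C, AcOH, cat. HCl, rt
Reagents that add atoms: none
Why: Hydrogenolysis of an electron-rich aryl aldehyde: reduction to the benzylic alcohol and acid-assisted hydrogenolysis of the benzylic C–O bond should give the methyl group. The methyl ethers and the phenol are inert.

Step 6
Reactants: 16 2,3-dimethoxy-5-methylphenol; 6 chlorotriisopropylsilane
Product: 17 (2,3-dimethoxy-5-methylphenoxy)triisopropylsilane
Conditions: imidazole, DMF, rt
Reagents that add atoms: none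
Why: Standard imidazole-assisted silylation of a phenol. The bulky silyl ether is chosen because it does not direct lithiation and shields its own ortho position in step 7.

Step 7
Reactants: 17 (2,3-dimethoxy-5-methylphenoxy)triisopropylsilane
Product: 19 2,3-dimethoxy-6-methyl-4-(triisopropylsilyloxy)benzoic acid, via aryllithium 18 (not isolated)
Conditions: n-BuLi, TMEDA, THF, 0 °C; CO2, −78 °C → rt; 1 M HCl
Reagents that add atoms: carbon dioxide, O=C=O
Why: Directed ortho-metalation: the only ring C–H beside a coordinating methoxy group lies between the outer methoxy and the methyl group, while the C–H beside the silyl ether is shielded and not activated; CO2 then carboxylates the aryllithium. Lithiation of 1,2,3-trialkoxybenzenes next to an outer alkoxy group is the supporting analogy.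

Step 8
Reactants: 19 2,3-dimethoxy-6-methyl-4-(triisopropylsilyloxy)benzoic acid; 20 2,4-dihydroxy-6-methylbenzaldehyde
Product: 22 4-formyl-3-hydroxy-5-methylphenyl 2,3-dimethoxy-6-methyl-4-(triisopropylsilyloxy)benzoate, via mixed anhydride 21 (not isolated)
Conditions: (CF3CO)2O, toluene, rt
Reagents that add atoms: none
Why: Esterification through the mixed trifluoroacetic anhydride, the standard activation of electron-rich, doubly ortho-substituted benzoic acids in depside synthesis. Of the two phenols of 20 only O4–H should react, because O2–H is hydrogen-bonded to and flanked by the formyl group.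

Step 9
Reactants: 22 4-formyl-3-hydroxy-5-methylphenyl 2,3-dimethoxy-6-methyl-4-(triisopropylsilyloxy)benzoate
Product: 23 3-(benzyloxy)-4-formyl-5-methylphenyl 2,3-dimethoxy-6-methyl-4-(triisopropylsilyloxy)benzoate
Conditions: BnBr, K2CO3, DMF, rt
Reagents that add atoms: benzyl bromide, BrCc1ccccc1
Why: Williamson O-benzylation of the chelated phenol under carbonate base. The hindered triisopropylsilyl aryl ether and the doubly ortho-substituted aryl ester should tolerate these mild anhydrous conditions.

Step 10
Reactants: 23 3-(benzyloxy)-4-formyl-5-methylphenyl 2,3-dimethoxy-6-methyl-4-(triisopropylsilyloxy)benzoate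
Product: 24 2-(benzyloxy)-4-{[2,3-dimethoxy-6-methyl-4-(triisopropylsilyloxy)benzoyl]oxy}-6-methylbenzoic acid
Conditions: NaClO2, NaH2PO4, 2-methylbut-2-ene, t-BuOH/THF/H2O, rt
Reagents that add atoms: sodium chlorite, [Na+].[O-]Cl=O
Why: Pinnick oxidation of the aldehyde to the acid. The alkene scavenges HOCl so that the electron-rich rings are not chlorinated, and the esters and the silyl and benzyl ethers are untouched.

Step 11
Reactants: 24 2-(benzyloxy)-4-{[2,3-dimethoxy-6-methyl-4-(triisopropylsilyloxy)benzoyl]oxy}-6-methylbenzoic acid; 14 benzyl 4-hydroxy-6-methyl-2-(triisopropylsilyloxy)benzoate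
Product: 26 benzyl 4-{[2-(benzyloxy)-4-{[2,3-dimethoxy-6-methyl-4-(triisopropylsilyloxy)benzoyl]oxy}-6-methylbenzoyl]oxy}-6-methyl-2-(triisopropylsilyloxy)benzoate, via mixed anhydride 25 (not isolated)
Conditions: (CF3CO)2O, toluene, rt
Reagents that add atoms: none
Why: Second mixed-anhydride esterification. O4–H is the only free hydroxyl of 14, so no site selectivity is required, and the strong activation answers the hindrance of acid 24.

Step 12
Reactants: 26 benzyl 4-{[2-(benzyloxy)-4-{[2,3-dimethoxy-6-methyl-4-(triisopropylsilyloxy)benzoyl]oxy}-6-methylbenzoyl]oxy}-6-methyl-2-(triisopropylsilyloxy)benzoate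
Product: 27 benzyl 4-{[2-(benzyloxy)-4-[(4-hydroxy-2,3-dimethoxy-6-methylbenzoyl)oxy]-6-methylbenzoyl]oxy}-2-hydroxy-6-methylbenzoate
Conditions: Bu4NF, AcOH (1:1), THF, 0 °C
Reagents that add atoms: none
Why: Fluoride should cleave both aryl O–Si bonds, while acetic acid protonates the phenoxides as they form and so should prevent attack on, or migration of, the aryl esters. The benzyl ether and benzyl ester are inert.

Step 13
Reactants: 27 benzyl 4-{[2-(benzyloxy)-4-[(4-hydroxy-2,3-dimethoxy-6-methylbenzoyl)oxy]-6-methylbenzoyl]oxy}-2-hydroxy-6-methylbenzoate
Product: 28 4-{[4-[(4-hydroxy-2,3-dimethoxy-6-methylbenzoyl)oxy]-2-hydroxy-6-methylbenzoyl]oxy}-2-hydroxy-6-methylbenzoic acid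
Conditions: H2 (1 atm), Pd/C, EtOAc, rt
Reagents that add atoms: none
Why: Hydrogenolysis of the benzyl ether and the benzyl ester over palladium on carbon under neutral conditions at room temperature. These conditions should neither cleave the aryl esters nor decarboxylate the salicylic acid terminus.

## Compound list

1 | benzyl diazoacetate | [N-]=[N+]=CC(=O)OCc1ccccc1 | starting material
2 | methacrolein (2-methylprop-2-enal) | C=C(C)C=O | starting material
3 | benzyl 2-diazo-3-hydroxy-4-methylpent-4-enoate (racemic) | C=C(C)C(O)C(=[N+]=[N-])C(=O)OCc1ccccc1 | intermediate
4 | benzyl 2-diazo-4-methyl-3-oxopent-4-enoate | C=C(C)C(=O)C(=[N+]=[N-])C(=O)OCc1ccccc1 | intermediate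
5 | acetylene | C#C | starting material
6 | chlorotriisopropylsilane | CC(C)[Si](Cl)(C(C)C)C(C)C | starting material
7 | lithium acetylide | [Li+].[C-]#C | intermediate
8 | lithium ethynolate | [Li+].[O-]C#C | intermediate
9 | (triisopropylsilyloxy)acetylene | C#CO[Si](C(C)C)(C(C)C)C(C)C | intermediate
10 | benzyl 3-methyl-2-(oxomethylidene)but-3-enoate (vinylketene) | C=C(C)C(=C=O)C(=O)OCc1ccccc1 | intermediate
11 | benzyl 4-oxo-1-(prop-1-en-2-yl)-2-(triisopropylsilyloxy)cyclobut-2-ene-1-carboxylate (racemic) | C=C(C)C1(C(=O)OCc2ccccc2)C(=O)C=C1O[Si](C(C)C)(C(C)C)C(C)C | intermediate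
12 | benzyl (2Z)-5-oxo-2-(prop-1-en-2-yl)-3-(triisopropylsilyloxy)penta-2,4-dienoate (dienylketene) | O=C=C/C(O[Si](C(C)C)(C(C)C)C(C)C)=C(\C(C)=C)C(=O)OCc1ccccc1 | intermediate
13 | benzyl 2-methyl-4-oxo-6-(triisopropylsilyloxy)cyclohexa-1,5-diene-1-carboxylate | O=C1C=C(O[Si](C(C)C)(C(C)C)C(C)C)C(C(=O)OCc2ccccc2)=C(C)C1 | intermediate
14 | benzyl 4-hydroxy-6-methyl-2-(triisopropylsilyloxy)benzoate | Cc1cc(O)cc(O[Si](C(C)C)(C(C)C)C(C)C)c1C(=O)OCc1ccccc1 | intermediate
15 | 3-hydroxy-4,5-dimethoxybenzaldehyde | COc1cc(C=O)cc(O)c1OC | starting material
16 | 2,3-dimethoxy-5-methylphenol | COc1cc(C)cc(O)c1OC | intermediate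
17 | (2,3-dimethoxy-5-methylphenoxy)triisopropylsilane | COc1cc(C)cc(O[Si](C(C)C)(C(C)C)C(C)C)c1OC | intermediate
18 | [2,3-dimethoxy-6-methyl-4-(triisopropylsilyloxy)phenyl]lithium | COc1c(OC)c(O[Si](C(C)C)(C(C)C)C(C)C)cc(C)c1[Li] | intermediate
19 | 2,3-dimethoxy-6-methyl-4-(triisopropylsilyloxy)benzoic acid | COc1c(OC)c(O[Si](C(C)C)(C(C)C)C(C)C)cc(C)c1C(=O)O | intermediate
20 | 2,4-dihydroxy-6-methylbenzaldehyde | Cc1cc(O)cc(O)c1C=O | starting material
21 | 2,3-dimethoxy-6-methyl-4-(triisopropylsilyloxy)benzoic trifluoroacetic anhydride | COc1c(OC)c(O[Si](C(C)C)(C(C)C)C(C)C)cc(C)c1C(=O)OC(=O)C(F)(F)F | intermediate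
22 | 4-formyl-3-hydroxy-5-methylphenyl 2,3-dimethoxy-6-methyl-4-(triisopropylsilyloxy)benzoate | COc1c(OC)c(O[Si](C(C)C)(C(C)C)C(C)C)cc(C)c1C(=O)Oc1cc(C)c(C=O)c(O)c1 | intermediate
23 | 3-(benzyloxy)-4-formyl-5-methylphenyl 2,3-dimethoxy-6-methyl-4-(triisopropylsilyloxy)benzoate | COc1c(OC)c(O[Si](C(C)C)(C(C)C)C(C)C)cc(C)c1C(=O)Oc1cc(C)c(C=O)c(OCc2ccccc2)c1 | intermediate
24 | 2-(benzyloxy)-4-{[2,3-dimethoxy-6-methyl-4-(triisopropylsilyloxy)benzoyl]oxy}-6-methylbenzoic acid | COc1c(OC)c(O[Si](C(C)C)(C(C)C)C(C)C)cc(C)c1C(=O)Oc1cc(C)c(C(=O)O)c(OCc2ccccc2)c1 | intermediate
25 | mixed trifluoroacetic anhydride of 24 | COc1c(OC)c(O[Si](C(C)C)(C(C)C)C(C)C)cc(C)c1C(=O)Oc1cc(C)c(C(=O)OC(=O)C(F)(F)F)c(OCc2ccccc2)c1 | intermediate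
26 | benzyl 4-{[2-(benzyloxy)-4-{[2,3-dimethoxy-6-methyl-4-(triisopropylsilyloxy)benzoyl]oxy}-6-methylbenzoyl]oxy}-6-methyl-2-(triisopropylsilyloxy)benzoate | COc1c(OC)c(O[Si](C(C)C)(C(C)C)C(C)C)cc(C)c1C(=O)Oc1cc(C)c(C(=O)Oc2cc(C)c(C(=O)OCc3ccccc3)c(O[Si](C(C)C)(C(C)C)C(C)C)c2)c(OCc2ccccc2)c1 | intermediate
27 | benzyl 4-{[2-(benzyloxy)-4-[(4-hydroxy-2,3-dimethoxy-6-methylbenzoyl)oxy]-6-methylbenzoyl]oxy}-2-hydroxy-6-methylbenzoate | COc1c(OC)c(O)cc(C)c1C(=O)Oc1cc(C)c(C(=O)Oc2cc(C)c(C(=O)OCc3ccccc3)c(O)c2)c(OCc2ccccc2)c1 | intermediate
28 | 4-{[4-[(4-hydroxy-2,3-dimethoxy-6-methylbenzoyl)oxy]-2-hydroxy-6-methylbenzoyl]oxy}-2-hydroxy-6-methylbenzoic acid | COc1c(O)cc(C)c(C(=O)Oc2cc(C)c(C(=O)Oc3cc(C)c(C(=O)O)c(O)c3)c(O)c2)c1OC | target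

## Step count and risk

Total number of steps: 13. Longest linear sequence: 9 steps (steps 5 to 13, from 15 to 28).

Least certain steps:

Step 4 (key step). The most likely failure is collapse of the ketene–ynol ether adduct through the ester carbonyl oxygen to a pyranone, or through the vinyl terminus so that the silyl group ends on O4. Dimerisation of the acylketene is a further risk. The cause is that the stabilised enolate of the adduct has three nucleophilic ends and nothing in 10 enforces closure at carbon. The fallback uses known depside chemistry, sets out from 24 and returns at 27. Purchased 2,4-dihydroxy-6-methylbenzoic acid would be alkylated at the carboxylate (BnBr, KHCO3, DMF) to benzyl 2,4-dihydroxy-6-methylbenzoate F1. Acid 24, activated as 25 with (CF3CO)2O, should acylate F1 at the unchelated O4 only, giving benzyl 4-{[2-(benzyloxy)-4-{[2,3-dimethoxy-6-methyl-4-(triisopropylsilyloxy)benzoyl]oxy}-6-methylbenzoyl]oxy}-2-hydroxy-6-methylbenzoate F2. Bu4NF/AcOH would then remove the single silyl ether of ring A to give 27. The oxygens of ring C are then told apart by the hydrogen bond of O2–H to the ester carbonyl instead of by ring construction.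

Step 3. Monolithium acetylide may disproportionate to the insoluble dilithium compound on warming, the ynolate may be metalated a second time, or silylation may occur at carbon to give a silylketene. The parent ynolate lacks the substituent that stabilises its homologues. The fallback changes the source of the ynolate; it sets out from 6 and returns at 9. Purchased 3-phenylisoxazole would be lithiated with n-BuLi in THF at −78 °C to 5-lithio-3-phenylisoxazole F3. On warming, F3 should fragment to benzonitrile and 8, which 6 silylates at oxygen to give 9.

Step 7. Lithiation may take place at the benzylic methyl group or beside the silyl ether, or the silyl group may migrate, because the wanted C–H is flanked on both sides. The fallback replaces C–H metalation by carbonylation of a phenol-derived triflate; it sets out from 16 and returns at 19.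
- O2 with Co(salen) (N,N'-bis(salicylidene)ethylenediaminocobalt, divalent cobalt) in DMF should oxidise 16 at the para position to 2,3-dimethoxy-5-methylcyclohexa-2,5-diene-1,4-dione F4.
- Na2S2O4 would reduce F4 to 2,3-dimethoxy-5-methylbenzene-1,4-diol F5.
- One equivalent of 6 with imidazole should silylate the less hindered hydroxyl, giving 2,3-dimethoxy-6-methyl-4-(triisopropylsilyloxy)phenol F6.
- (CF3SO2)2O and pyridine would give 2,3-dimethoxy-6-methyl-4-(triisopropylsilyloxy)phenyl trifluoromethanesulfonate F7.
- Hydroxycarbonylation of F7 (Pd(OAc)2, dppf, CO, KOAc, DMSO/H2O) would give 19.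

Step 9. The aryl silyl ether may be lost, or the aryl ester cleaved or transferred by phenoxide, under carbonate base. The fallback protects ring B before the ester is formed; it sets out from 20 and returns at 23.
- Allyl bromide with one equivalent of K2CO3 in acetone should alkylate the unchelated hydroxyl to 4-(allyloxy)-2-hydroxy-6-methylbenzaldehyde F8.
- BnBr/K2CO3 in DMF would give 4-(allyloxy)-2-(benzyloxy)-6-methylbenzaldehyde F9.
- Pd(PPh3)4 (zerovalent palladium) with morpholine would remove the allyl group to give 2-(benzyloxy)-4-hydroxy-6-methylbenzaldehyde F10.
- Acylation of F10 with 19 through 21 ((CF3CO)2O, toluene) would give 23 without any base meeting the depside.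

## Further compounds

F1 | step 4 | benzyl 2,4-dihydroxy-6-methylbenzoate | Cc1cc(O)cc(O)c1C(=O)OCc1ccccc1
F2 | step 4 | benzyl 4-{[2-(benzyloxy)-4-{[2,3-dimethoxy-6-methyl-4-(triisopropylsilyloxy)benzoyl]oxy}-6-methylbenzoyl]oxy}-2-hydroxy-6-methylbenzoate | COc1c(OC)c(O[Si](C(C)C)(C(C)C)C(C)C)cc(C)c1C(=O)Oc1cc(C)c(C(=O)Oc2cc(C)c(C(=O)OCc3ccccc3)c(O)c2)c(OCc2ccccc2)c1
F3 | step 3 | 5-lithio-3-phenylisoxazole | [Li]c1cc(-c2ccccc2)no1
F4 | step 7 | 2,3-dimethoxy-5-methylcyclohexa-2,5-diene-1,4-dione | COC1=C(OC)C(=O)C(C)=CC1=O
F5 | step 7 | 2,3-dimethoxy-5-methylbenzene-1,4-diol | COc1c(O)cc(C)c(O)c1OC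
F6 | step 7 | 2,3-dimethoxy-6-methyl-4-(triisopropylsilyloxy)phenol | COc1c(O[Si](C(C)C)(C(C)C)C(C)C)cc(C)c(O)c1OC
F7 | step 7 | 2,3-dimethoxy-6-methyl-4-(triisopropylsilyloxy)phenyl trifluoromethanesulfonate | COc1c(O[Si](C(C)C)(C(C)C)C(C)C)cc(C)c(OS(=O)(=O)C(F)(F)F)c1OC
F8 | step 9 | 4-(allyloxy)-2-hydroxy-6-methylbenzaldehyde | C=CCOc1cc(C)c(C=O)c(O)c1
F9 | step 9 | 4-(allyloxy)-2-(benzyloxy)-6-methylbenzaldehyde | C=CCOc1cc(C)c(C=O)c(OCc2ccccc2)c1
F10 | step 9 | 2-(benzyloxy)-4-hydroxy-6-methylbenzaldehyde | Cc1cc(O)cc(OCc2ccccc2)c1C=O
A1 | alternative 1 | 2,3-dimethoxy-6-methyl-4-(triisopropylsilyloxy)benzoic acid | COc1c(OC)c(O[Si](C(C)C)(C(C)C)C(C)C)cc(C)c1C(=O)O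
A2 | alternative 1 | 2-iodo-3,4-dimethoxy-5-(triisopropylsilyloxy)phenyl 4-chlorobenzenesulfonate | COc1c(OC)c(O[Si](C(C)C)(C(C)C)C(C)C)cc(OS(=O)(=O)c2ccc(Cl)cc2)c1I
A3 | alternative 1 | 1,2-didehydro-3,4-dimethoxy-5-(triisopropylsilyloxy)benzene | COC1=C(OC)C(O[Si](C(C)C)(C(C)C)C(C)C)=CC#C1
A4 | alternative 2 | methyl 3-methoxy-6-methyl-2,4-dioxocyclohexane-1-carboxylate (mixture of stereoisomers) | COC1C(=O)CC(C)C(C(=O)OC)C1=O
A5 | alternative 2 | methyl 4-methoxy-3-oxobutanoate | COCC(=O)CC(=O)OC
A6 | alternative 2 | methyl (E)-but-2-enoate | C/C=C/C(=O)OC
A7 | alternative 2 | methyl 2,4-dihydroxy-3-methoxy-6-methylbenzoate | COC(=O)c1c(C)cc(O)c(OC)c1O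
A8 | alternative 3 | benzyl 4-(2,4-dihydroxy-6-methylbenzoyl)oxy-2-hydroxy-6-methylbenzoate | Cc1cc(O)cc(O)c1C(=O)Oc1cc(C)c(C(=O)OCc2ccccc2)c(O)c1
A9 | alternative 3 | 6-(2,4-dioxopentyl)-2,2-dimethyl-4H-1,3-dioxin-4-one | CC(=O)CC(=O)CC1=CC(=O)OC(C)(C)O1
A10 | alternative 3 | benzyl 2,4-dihydroxy-6-methylbenzoate | Cc1cc(O)cc(O)c1C(=O)OCc1ccccc1
A11 | alternative 3 | benzyl 2-hydroxy-6-methyl-4-[(3,5,7-trioxooctanoyl)oxy]benzoate | CC(=O)CC(=O)CC(=O)CC(=O)Oc1cc(C)c(C(=O)OCc2ccccc2)c(O)c1
A12 | alternative 3 | oct-1-ene-1,3,5,7-tetraone | O=C=CC(=O)CC(=O)CC(C)=O
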